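**Retrosynthetic overview** (C1 = ring carbinol carbon, C2/C3 = ring CH2CH2, C4 = CMeCl, C5 = CHBr, C6 = ring CH2 between C5 and C1, C7 = side-chain sp2 carbon on C1)
1. Side chain: the C7–C8 bond comes from a C7 Weinreb amide and a Grignard reagent that already carries the (R)-carbinol (Corey–Bakshi–Shibata reduction); the C7 ketone is then methylenated.
2. trans-Br/Cl: the ring alkene C4=C5 is halogenated through a temporary 7-oxabicyclo[2.2.1]heptane, in which the C1 oxygen bridges to C4 while bromine adds anti at C5; C4–O is then exchanged for C4–Cl with retention.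
3. The cyclohexene (the only carbocycle) is closed at C6–C1 by Ireland–Claisen rearrangement of a 3-hydroxy-6-methyl-6-vinyl oxan-2-one made from (S)-linalool, which supplies C1–C6 and the C4 methyl.
4. Enabling feature: C1 is a carbinol carbon bearing sp2 C7 and lies 1,4 to the methyl-bearing C4 across C2–C3, while C5–C6 is a latent vinyl group on C4. With C7 at the carboxyl level and tied to C4 through oxygen, C1=C7–O–C4–C5=C6 is an allyl vinyl ether locked in a six-membered lactone, so the linalool carbinol stereocenter (C4) is transferred to C1.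
5. Ring order: oxan-2-one (temporary) → cyclohexene (key step) → oxygen bridge (temporary, opened again).

Key step: step 5

Assumption: (S)-(+)-linalool of high enantiomeric purity is taken as a commercial chiral pool material.

**Step 1**
Reactants: 1 (S)-(+)-linalool [(3S)-3,7-dimethylocta-1,6-dien-3-ol]
Product: 2 (5S)-5-ethenyl-5-methyloxolan-2-ol (lactol of (4S)-4-hydroxy-4-methylhex-5-enal; anomer mixture)
Conditions: O3 (1 equiv), CH2Cl2/MeOH, −78 °C; then Me2S, −78 °C → rt
Reagents that add atoms: ozone, [O-][O+]=O
Why: Chemoselective ozonolysis, in which the electron-rich trisubstituted alkene should react far faster than the vinyl group next to the carbinol oxygen, so that reductive work-up gives the hydroxy aldehyde, which closes to the lactol with the tertiary stereocenter untouched.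

**Step 2**
Reactants: 2 (5S)-5-ethenyl-5-methyloxolan-2-ol
Product: 4 (6S)-6-ethenyl-6-methyloxan-2-ol (anomer mixture), via enol ether 3 (not isolated)
Conditions: MeOCH2PPh3Cl, KOtBu, THF, 0 °C → rt; then 0.5 M HCl, THF/H2O, 0 °C → rt
Reagents that add atoms: (methoxymethyl)triphenylphosphonium chloride, COC[P+](c1ccccc1)(c1ccccc1)c1ccccc1.[Cl-]; water, O
Why: Wittig methoxymethylenation of the open hydroxy aldehyde form of the lactol (the standard one-carbon homologation of lactols), followed by mild acid hydrolysis of the enol ether, whose oxocarbenium ion is trapped by the tertiary hydroxyl to give the six-membered lactol without touching the stereocenter.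

**Step 3**
Reactants: 4 (6S)-6-ethenyl-6-methyloxan-2-ol
Product: 5 (6S)-6-ethenyl-6-methyloxan-2-one
Conditions: TEMPO (2,2,6,6-tetramethylpiperidin-1-oxyl, cat.), PhI(OAc)2, CH2Cl2, rt
Reagents that add atoms: none
Why: Nitroxyl-catalysed oxidation of a lactol to the lactone under neutral, chromium-free conditions that should leave the vinyl group and the tertiary allylic C–O bond intact.

**Step 4**
Reactants: 5 (6S)-6-ethenyl-6-methyloxan-2-one
Product: 6 (6S)-6-ethenyl-3-hydroxy-6-methyloxan-2-one (both C3 epimers)
Conditions: KN(SiMe3)2, THF, −78 °C; 2-(phenylsulfonyl)-3-phenyloxaziridine, −78 °C; AcOH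
Reagents that add atoms: 2-(phenylsulfonyl)-3-phenyloxaziridine, O=S(=O)(c1ccccc1)N1OC1c1ccccc1
Why: Davis-type hydroxylation of the potassium enolate, which can only form at C3 of the lactone; the new carbinol carbon is left as an epimer mixture because it becomes trigonal again in step 5.

**Step 5**
Reactants: 6 (6S)-6-ethenyl-3-hydroxy-6-methyloxan-2-one
Product: 10 (1S)-1-hydroxy-4-methylcyclohex-3-ene-1-carboxylic acid, via silyl ether lactone 7 (not isolated), via bis-silyl ketene acetal 8 (not isolated), via bis-silyl ester 9 (not isolated)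
Conditions: Me3SiCl/Et3N, LiN(iPr)2 (2.3 equiv), THF, −78 °C → rt; PhMe, 100 °C; then 1 M HCl, THF, rt
Reagents that add atoms: none
Why: O-Silylation and enolization in the flask give the cyclic bis-silyl ketene acetal, in which C(OSi)=C(OSi)–O–C(Me)–CH=CH2 is an allyl vinyl ether whose two ends are tied together by the two ring methylenes, and heating triggers a [3,3]-sigmatropic Ireland–Claisen shift that joins the vinyl terminus to the silyloxy-bearing enol carbon while the lactone C–O bond breaks. The closest known reaction type is the Claisen rearrangement of silyl ketene acetals of lactones that carry a vinyl group on the carbinol carbon, which gives cycloalkene carboxylic acids, together with the analogous rearrangement of 6-alkenyl-1,4-dioxan-2-one ketene acetals to dihydropyrans. The cyclohexene is closed as a lactone-to-carbocycle transposition through a boat-shaped, bicyclo[2.2.2]octane-like transition state, the only one the two-carbon tether allows, so the new ring alkene is necessarily cis and trisubstituted. The new quaternary carbinol center is set by 1,4-chirality transfer: the (S)-configured carbinol carbon of the lactone holds the vinyl group over one face of the ketene acetal only, which translates into the (S) configuration of the acid while the old stereocenter becomes the sp2 methyl-bearing ring carbon. The step needs complete suprafacial transfer without ionization of the tertiary allylic C–O bond, which a non-polar solvent, the absence of Lewis acid and the acceleration by the silyloxy donors should secure; both C3 epimers of 6 converge because that carbon is trigonal in the ketene acetal.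

**Step 6**
Reactants: 10 (1S)-1-hydroxy-4-methylcyclohex-3-ene-1-carboxylic acid
Product: 11 methyl (1S)-1-hydroxy-4-methylcyclohex-3-ene-1-carboxylate
Conditions: MeI, K2CO3, DMF, rt
Reagents that add atoms: iodomethane, CI
Why: Carboxylate O-alkylation (SN2) that leaves the tertiary hydroxyl free; the methyl ester is chosen because a free acid or an amide would compete with the hydroxyl as internal nucleophile in step 7.

**Step 7**
Reactants: 11 methyl (1S)-1-hydroxy-4-methylcyclohex-3-ene-1-carboxylate
Product: 12 methyl (1S,3R,4R)-3-bromo-4-methyl-7-oxabicyclo[2.2.1]heptane-1-carboxylate (bromine anti to the oxygen bridge)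
Conditions: N-bromosuccinimide, CH2Cl2, 0 °C, dark
Reagents that add atoms: N-bromosuccinimide, O=C1CCC(=O)N1Br
Why: Bromoetherification, in which only the bromonium ion on the face anti to the C1 hydroxyl can be captured by that hydroxyl at the methyl-bearing (Markovnikov) carbon across the ring, as in the cyclization of terpinen-4-ol to 1,4-cineole derivatives, so the anti-addition mechanism should place bromine trans to the C1 oxygen.

**Step 8**
Reactants: 12 methyl (1S,3R,4R)-3-bromo-4-methyl-7-oxabicyclo[2.2.1]heptane-1-carboxylate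
Product: 14 methyl (1S,3R,4R)-3-bromo-4-chloro-1-hydroxy-4-methylcyclohexane-1-carboxylate, via dichloroboryl ether 13 (not isolated)
Conditions: BCl3, CH2Cl2, −78 °C; then H2O, 0 °C
Reagents that add atoms: boron trichloride, ClB(Cl)Cl
Why: Boron trihalide cleavage of the strained bridged ether, in which only the C–O bond at the methyl-bearing carbon should ionize (the other is alpha to the ester) with help from the anti-periplanar bromine as a bromonium ion, which chloride opens at the tertiary carbon from the face the oxygen left (double inversion, net retention), giving chlorine cis to the C1 oxygen and trans to bromine.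

**Step 9**
Reactants: 14 methyl (1S,3R,4R)-3-bromo-4-chloro-1-hydroxy-4-methylcyclohexane-1-carboxylate
Product: 15 (1S,3R,4R)-3-bromo-4-chloro-1-hydroxy-N-methoxy-N,4-dimethylcyclohexane-1-carboxamide
Conditions: MeNHOMe·HCl, iPrMgCl, THF, −20 → 0 °C
Reagents that add atoms: N,O-dimethylhydroxylamine hydrochloride, CNOC.Cl
Why: Weinreb amide formation by aminolysis of the ester with the chloromagnesium amide, assisted by the neighbouring magnesium alkoxide; in the preferred chair both halogens should be equatorial and have no anti-periplanar ring hydrogen, so elimination by the Grignard base is not expected at low temperature.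

**Step 10**
Reactants: 15 (1S,3R,4R)-3-bromo-4-chloro-1-hydroxy-N-methoxy-N,4-dimethylcyclohexane-1-carboxamide
Product: 16 (1S,3R,4R)-3-bromo-4-chloro-N-methoxy-N,4-dimethyl-1-(triethylsilyloxy)cyclohexane-1-carboxamide
Conditions: Et3SiOTf, 2,6-lutidine, CH2Cl2, −78 → 0 °C
Reagents that add atoms: triethylsilyl trifluoromethanesulfonate, CC[Si](CC)(CC)OS(=O)(=O)C(F)(F)F
Why: Silylation of the hindered tertiary alcohol with a silyl triflate and a hindered pyridine base, which blocks alpha-ketol rearrangement and alkoxide side reactions in the carbonyl steps that follow.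

**Step 11**
Reactants: 17 3-chloropropanoyl chloride; 18 isopropenylmagnesium bromide
Product: 19 5-chloro-2-methylpent-1-en-3-one
Conditions: CuI (5 mol %), THF, −78 °C
Reagents that add atoms: none
Why: Copper-catalysed acylation of a Grignard reagent by an acid chloride, which should stop at the ketone at low temperature and leave the primary chloride untouched.

**Step 12**
Reactants: 19 5-chloro-2-methylpent-1-en-3-one
Product: 20 (3R)-5-chloro-2-methylpent-1-en-3-ol
Conditions: (S)-2-methyl-CBS-oxazaborolidine (10 mol %), BH3·SMe2, THF, −30 °C; then MeOH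
Reagents that add atoms: none
Why: Corey–Bakshi–Shibata reduction, in which the isopropenyl group acts as the large substituent, so the (S)-catalyst should deliver hydride to give the (R)-carbinol in the same sense as acetophenone gives (R)-1-phenylethanol.

**Step 13**
Reactants: 20 (3R)-5-chloro-2-methylpent-1-en-3-ol
Product: 21 [(3R)-5-chloro-2-methylpent-1-en-3-yl]oxy(triethyl)silane
Conditions: Et3SiCl, imidazole, CH2Cl2, 0 °C → rt
Reagents that add atoms: chlorotriethylsilane, CC[Si](Cl)(CC)CC
Why: Standard silylation of the secondary allylic alcohol; the triethylsilyl ether should survive Grignard formation and is removed together with the ring silyl ether in the last step.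

**Step 14**
Reactants: 21 [(3R)-5-chloro-2-methylpent-1-en-3-yl]oxy(triethyl)silane; 16 (1S,3R,4R)-3-bromo-4-chloro-N-methoxy-N,4-dimethyl-1-(triethylsilyloxy)cyclohexane-1-carboxamide
Product: 23 (4R)-1-[(1S,3R,4R)-3-bromo-4-chloro-4-methyl-1-(triethylsilyloxy)cyclohexyl]-5-methyl-4-(triethylsilyloxy)hex-5-en-1-one, via Grignard reagent 22 (not isolated)
Conditions: Mg, THF, reflux (21 → 22); then 16, THF, 0 °C → rt; aq. NH4Cl
Reagents that add atoms: none
Why: Grignard formation from the primary chloride and acyl substitution on the Weinreb amide, whose magnesium chelate should stop the addition at the ketone stage; alkyl Grignard reagents are not expected to exchange with or displace the hindered secondary bromide and tertiary chloride at these temperatures.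

**Step 15**
Reactants: 23 (4R)-1-[(1S,3R,4R)-3-bromo-4-chloro-4-methyl-1-(triethylsilyloxy)cyclohexyl]-5-methyl-4-(triethylsilyloxy)hex-5-en-1-one
Product: 24 triethyl{[(1S,3R,4R)-3-bromo-4-chloro-4-methyl-1-[(5R)-6-methyl-5-(triethylsilyloxy)hepta-1,6-dien-2-yl]cyclohexyl]oxy}silane
Conditions: Cp2TiMe2, PhMe, 70 °C, dark
Reagents that add atoms: dimethyltitanocene (Cp2TiMe2), [CH3-].[CH3-].[Ti+4].c1cc[cH-]c1.c1cc[cH-]c1
Why: Petasis methylenation, which should convert the hindered, enolizable alpha-silyloxy ketone to the 1,1-disubstituted alkene under non-basic, non-reducing conditions that spare the vicinal bromochloride.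

**Step 16**
Reactants: 24 triethyl{[(1S,3R,4R)-3-bromo-4-chloro-4-methyl-1-[(5R)-6-methyl-5-(triethylsilyloxy)hepta-1,6-dien-2-yl]cyclohexyl]oxy}silane
Product: 25 (1S,3R,4R)-3-bromo-4-chloro-1-[(5R)-5-hydroxy-6-methylhepta-1,6-dien-2-yl]-4-methylcyclohexan-1-ol (target)
Conditions: HF·pyridine, pyridine/THF, 0 °C → rt
Reagents that add atoms: none
Why: Fluoride-mediated cleavage of both triethylsilyl ethers under buffered conditions, which should free the tertiary and the secondary allylic alcohol without ionizing the tertiary chloride or the allylic carbinols.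

**Compound list**
1 | (S)-(+)-linalool, (3S)-3,7-dimethylocta-1,6-dien-3-ol | C=C[C@@](C)(O)CCC=C(C)C | starting material
2 | (5S)-5-ethenyl-5-methyloxolan-2-ol | C=C[C@]1(C)CCC(O)O1 | intermediate
3 | (3S)-7-methoxy-3-methylhepta-1,6-dien-3-ol (enol ether, E/Z) | C=C[C@@](C)(O)CCC=COC | intermediate
4 | (6S)-6-ethenyl-6-methyloxan-2-ol | C=C[C@]1(C)CCCC(O)O1 | intermediate
5 | (6S)-6-ethenyl-6-methyloxan-2-one | C=C[C@]1(C)CCCC(=O)O1 | intermediate
6 | (6S)-6-ethenyl-3-hydroxy-6-methyloxan-2-one | C=C[C@]1(C)CCC(O)C(=O)O1 | intermediate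
7 | (6S)-6-ethenyl-6-methyl-3-(trimethylsilyloxy)oxan-2-one | C=C[C@]1(C)CCC(O[Si](C)(C)C)C(=O)O1 | intermediate
8 | (2S)-2-ethenyl-2-methyl-5,6-bis(trimethylsilyloxy)-3,4-dihydro-2H-pyran | C=C[C@]1(C)CCC(O[Si](C)(C)C)=C(O[Si](C)(C)C)O1 | intermediate
9 | trimethylsilyl (1S)-4-methyl-1-(trimethylsilyloxy)cyclohex-3-ene-1-carboxylate | C[Si](C)(C)OC(=O)[C@]1(O[Si](C)(C)C)CCC(C)=CC1 | intermediate
10 | (1S)-1-hydroxy-4-methylcyclohex-3-ene-1-carboxylic acid | OC(=O)[C@]1(O)CCC(C)=CC1 | intermediate
11 | methyl (1S)-1-hydroxy-4-methylcyclohex-3-ene-1-carboxylate | COC(=O)[C@]1(O)CCC(C)=CC1 | intermediate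
12 | methyl (1S,3R,4R)-3-bromo-4-methyl-7-oxabicyclo[2.2.1]heptane-1-carboxylate | COC(=O)[C@]1(O2)CC[C@]2(C)[C@H](Br)C1 | intermediate
13 | methyl (1S,3R,4R)-3-bromo-4-chloro-1-(dichloroboryloxy)-4-methylcyclohexane-1-carboxylate | COC(=O)[C@]1(OB(Cl)Cl)CC[C@@](C)(Cl)[C@H](Br)C1 | intermediate
14 | methyl (1S,3R,4R)-3-bromo-4-chloro-1-hydroxy-4-methylcyclohexane-1-carboxylate | COC(=O)[C@]1(O)CC[C@@](C)(Cl)[C@H](Br)C1 | intermediate
15 | (1S,3R,4R)-3-bromo-4-chloro-1-hydroxy-N-methoxy-N,4-dimethylcyclohexane-1-carboxamide | CON(C)C(=O)[C@]1(O)CC[C@@](C)(Cl)[C@H](Br)C1 | intermediate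
16 | (1S,3R,4R)-3-bromo-4-chloro-N-methoxy-N,4-dimethyl-1-(triethylsilyloxy)cyclohexane-1-carboxamide | CON(C)C(=O)[C@]1(O[Si](CC)(CC)CC)CC[C@@](C)(Cl)[C@H](Br)C1 | intermediate
17 | 3-chloropropanoyl chloride | ClCCC(Cl)=O | starting material
18 | isopropenylmagnesium bromide | CC(=C)[Mg]Br | starting material
19 | 5-chloro-2-methylpent-1-en-3-one | C=C(C)C(=O)CCCl | intermediate
20 | (3R)-5-chloro-2-methylpent-1-en-3-ol | C=C(C)[C@H](O)CCCl | intermediate
21 | [(3R)-5-chloro-2-methylpent-1-en-3-yl]oxy(triethyl)silane | C=C(C)[C@H](O[Si](CC)(CC)CC)CCCl | intermediate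
22 | [(3R)-4-methyl-3-(triethylsilyloxy)pent-4-en-1-yl]magnesium chloride | C=C(C)[C@H](O[Si](CC)(CC)CC)CC[Mg]Cl | intermediate
23 | (4R)-1-[(1S,3R,4R)-3-bromo-4-chloro-4-methyl-1-(triethylsilyloxy)cyclohexyl]-5-methyl-4-(triethylsilyloxy)hex-5-en-1-one | C=C(C)[C@H](O[Si](CC)(CC)CC)CCC(=O)[C@]1(O[Si](CC)(CC)CC)CC[C@@](C)(Cl)[C@H](Br)C1 | intermediate
24 | triethyl{[(1S,3R,4R)-3-bromo-4-chloro-4-methyl-1-[(5R)-6-methyl-5-(triethylsilyloxy)hepta-1,6-dien-2-yl]cyclohexyl]oxy}silane | C=C(C)[C@H](O[Si](CC)(CC)CC)CCC(=C)[C@]1(O[Si](CC)(CC)CC)CC[C@@](C)(Cl)[C@H](Br)C1 | intermediate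
25 | (1S,3R,4R)-3-bromo-4-chloro-1-[(5R)-5-hydroxy-6-methylhepta-1,6-dien-2-yl]-4-methylcyclohexan-1-ol | C=C(C)[C@H](O)CCC(=C)[C@]1(O)CC[C@@](C)(Cl)[C@H](Br)C1 | target

**Total step count:** 16. **Longest linear sequence:** 13 steps (steps 1–10 and 14–16).

**Steps most likely to fail**

Step 8. The bridged ether may ionize reversibly and close again on work-up, or the bromonium ion may lose a proton or be opened by chloride at the secondary carbon (loss of regiocontrol). The fallback replaces Lewis-acid cleavage with hydrolytic work-up by an acylative cleavage that traps the oxygen irreversibly. Setting out from 12, acetyl chloride with catalytic ZnCl2 in CH2Cl2 at 0 °C should acylate the bridge oxygen, so that the same bromine-assisted ionization and chloride capture end in methyl (1S,3R,4R)-1-acetoxy-3-bromo-4-chloro-4-methylcyclohexane-1-carboxylate F1. Methanolysis of the tertiary acetate (K2CO3, MeOH, 0 °C) then comes back to the route at 14.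

Step 5. The labile bis-silyl ketene acetal may be lost by hydrolysis or silyl scrambling before the slow boat-shaped rearrangement, or the tertiary allylic C–O bond may ionize (erosion of the chirality transfer, diene formation). The fallback uses a neutral enol ether Claisen rearrangement at the aldehyde oxidation level in place of ester enolate chemistry. Setting out from 6:
- Silylation (Et3SiCl, imidazole) should give (6S)-6-ethenyl-6-methyl-3-(triethylsilyloxy)oxan-2-one F2.
- Enolate triflation (KN(SiMe3)2, PhNTf2, THF, −78 °C) should give (2S)-2-ethenyl-2-methyl-5-(triethylsilyloxy)-3,4-dihydro-2H-pyran-6-yl trifluoromethanesulfonate F3.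
- Palladium-catalysed formate reduction (Pd(OAc)2, PPh3, HCO2H, Et3N) should give the robust cyclic enol ether (2S)-2-ethenyl-2-methyl-5-(triethylsilyloxy)-3,4-dihydro-2H-pyran F4.
- Heating (PhMe, sealed tube, 180 °C) should close the same bond through the same bicyclic boat and give (1S)-4-methyl-1-(triethylsilyloxy)cyclohex-3-ene-1-carbaldehyde F5.
- Pinnick oxidation (NaClO2, NaH2PO4, 2-methylbut-2-ene) should give (1S)-4-methyl-1-(triethylsilyloxy)cyclohex-3-ene-1-carboxylic acid F6.
- Mild acid (1 M HCl, THF) removes the silyl group and comes back to the route at 10.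

Step 14. Slow addition to the hindered amide may let the Grignard reagent act as a base (loss of formaldehyde from the N-methoxy group) or attack the halides on prolonged warming. The fallback replaces acyl substitution by aldehyde addition and re-oxidation. Setting out from 16, reduction with iBu2AlH (THF, −78 °C) should give (1S,3R,4R)-3-bromo-4-chloro-4-methyl-1-(triethylsilyloxy)cyclohexane-1-carbaldehyde F7. This aldehyde should accept Grignard reagent 22 at −78 °C to give (4R)-1-[(1S,3R,4R)-3-bromo-4-chloro-4-methyl-1-(triethylsilyloxy)cyclohexyl]-5-methyl-4-(triethylsilyloxy)hex-5-en-1-ol F8 as a mixture of epimers at the new carbinol carbon. Dess–Martin oxidation comes back to the route at 23.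

**Further compounds**
F1 | step 8 | methyl (1S,3R,4R)-1-acetoxy-3-bromo-4-chloro-4-methylcyclohexane-1-carboxylate | COC(=O)[C@]1(OC(C)=O)CC[C@@](C)(Cl)[C@H](Br)C1
F2 | step 5 | (6S)-6-ethenyl-6-methyl-3-(triethylsilyloxy)oxan-2-one | C=C[C@]1(C)CCC(O[Si](CC)(CC)CC)C(=O)O1
F3 | step 5 | (2S)-2-ethenyl-2-methyl-5-(triethylsilyloxy)-3,4-dihydro-2H-pyran-6-yl trifluoromethanesulfonate | C=C[C@]1(C)CCC(O[Si](CC)(CC)CC)=C(OS(=O)(=O)C(F)(F)F)O1
F4 | step 5 | (2S)-2-ethenyl-2-methyl-5-(triethylsilyloxy)-3,4-dihydro-2H-pyran | C=C[C@]1(C)CCC(O[Si](CC)(CC)CC)=CO1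
F5 | step 5 | (1S)-4-methyl-1-(triethylsilyloxy)cyclohex-3-ene-1-carbaldehyde | O=C[C@]1(O[Si](CC)(CC)CC)CCC(C)=CC1
F6 | step 5 | (1S)-4-methyl-1-(triethylsilyloxy)cyclohex-3-ene-1-carboxylic acid | OC(=O)[C@]1(O[Si](CC)(CC)CC)CCC(C)=CC1
F7 | step 14 | (1S,3R,4R)-3-bromo-4-chloro-4-methyl-1-(triethylsilyloxy)cyclohexane-1-carbaldehyde | O=C[C@]1(O[Si](CC)(CC)CC)CC[C@@](C)(Cl)[C@H](Br)C1
F8 | step 14 | (4R)-1-[(1S,3R,4R)-3-bromo-4-chloro-4-methyl-1-(triethylsilyloxy)cyclohexyl]-5-methyl-4-(triethylsilyloxy)hex-5-en-1-ol | C=C(C)[C@H](O[Si](CC)(CC)CC)CCC(O)[C@]1(O[Si](CC)(CC)CC)CC[C@@](C)(Cl)[C@H](Br)C1
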